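**Two runs.** The blue run climbs to 14.7% of its charge, lower than the 25.7% of the red run. Both hold the same incoming ligand, so they differ in equivalents, e = c(incoming ligand)/c(starting complex): 2.20 against 0.550.

| flask | starting complex | incoming ligand | remark | time |
|---|---|---|---|---|
| red | 0.25 mM | 0.55 mM | run made earlier |  |
| blue | 1 mM | 0.55 mM | run made earlier |  |
| flask | 0.50 mM | 0.550 mM |  | 15 min |

- red (time / min: complex with one exchanged / %): 0.417: 21.6; 0.833: 24.2; 2.00: 25.7; 4.00: 24.6; 10.0: 24.0
- blue (time / min: complex with one exchanged / %): 0.417: 12.8; 0.833: 14.3; 2.00: 14.7; 4.00: 14.0; 10.0: 12.3

(standard deviation of a reading: 0.3 percentage points)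

- percent here means starting complex units held: one homo dimer counts as two
- steps that have been proposed: starting complex + incoming ligand <-> leaving ligand + complex with one exchanged; complex with one exchanged + incoming ligand <-> leaving ligand + complex with two exchanged; leaving ligand + starting complex -> side product; 2 starting complex -> homo dimer

* when, up to 15 min, the flask holds most complex with one exchanged
* the amount of complex with one exchanged, in percent of the starting complex charged, at that time

**The order.** I take the top, as a percentage, to follow a power of e. The logarithm of the ratio of the two tops over the logarithm of the ratio of their e gives n, an apparent order in equivalents: 0.403. The flask has e = 1.10, so going from the red reading I expect a top of 19.4%.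

**The curve.** I expect the flask's curve to climb steeply, as the runs do. In the red run the fraction left to climb is 16.0% at 0.417 min and 5.84% at 0.833 min, so the knee comes early. Both runs read highest at 2.00 min, with lower readings at 0.833 min and 4.00 min, so I place the flask's top in that bracket. After that both runs fall slowly: at 10.0 min the red run keeps 93.4% of its top and the blue run 83.7%.

**The forecast.** It says 19.9% at 2 min, since the “peak time barely moves”.

**The flask.** It peaks at 1.55 min with 20.3%, 0.90 percentage points above my reckoning, while homo dimer holds 60.0% of the charge. Carried from this top down to the blue e with n = 0.403, the power gives 15.4% against the blue reading of 14.7%.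

    starting complex + incoming ligand ⇌ leaving ligand + complex with one exchanged (K = 52.0, k = 120 /M/s)
    complex with one exchanged + incoming ligand ⇌ leaving ligand + complex with two exchanged (K = 0.410, k = 280 /M/s)
    leaving ligand + starting complex → side product (k = 81.0 /M/s)
    2 starting complex → homo dimer (k = 250 /M/s)

**A neighbour.** The flask charged with 0.22 mM incoming ligand has e = 0.440, so n from the blue reading gives 13.4%. Its computed top is 12.6%.

(The earlier runs and the new flask are simulated from invented constants; scatter was added.)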